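## Retrosynthetic overview
1. Sigmoidin A is (2S)-eriodictyol carrying C-prenyl groups at C2' and C5', each ortho to a catechol oxygen. Only these two aryl–CH2 bonds are disconnected.
2. Both C–C bonds come from one isomerisation: a double photochemical 1,3 O→C prenyl shift of the 3',4'-di-O-prenyl ether, which has the same formula (C25H28O6).
3. The bis-ether comes from eriodictyol by O-prenylation, with the most acidic 7-OH blocked temporarily as a silyl ether.
4. No ring is formed. Rings A, B and C and the C2 (S) centre are bought intact and only have to be preserved, so free 4'-phenoxide and strong base are avoided throughout.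

**Assumption:** commercial natural eriodictyol (a bulk citrus / yerba-santa flavanone) is taken to be the (2S)-enantiomer, and its ee is checked by chiral HPLC before use.

## Route

**Step 1**
Reactants: **1**, (2S)-eriodictyol [(2S)-2-(3,4-dihydroxyphenyl)-5,7-dihydroxychroman-4-one]; **2**, triisopropylsilyl chloride
Product: **3**, (2S)-2-(3,4-dihydroxyphenyl)-5-hydroxy-7-(triisopropylsilyloxy)chroman-4-one
Conditions: TIPSCl (1.05 equiv), imidazole (2.2 equiv), DMF, 0 °C
Reagents that add atoms: TIPSCl, CC(C)[Si](Cl)(C(C)C)C(C)C
Why: Chemoselective phenol silylation, because under a weak base only the vinylogous-acid 7-OH (pKa ≈ 7, against ≈ 9 for the catechol and a chelated 5-OH) is appreciably ionised, so one equivalent of bulky silyl chloride goes there, C2 is untouched, and the ring-opening 4'-phenoxide is not generated.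

**Step 2**
Reactants: **3**; **4**, prenol (3-methylbut-2-en-1-ol)
Product: **5**, (2S)-2-[3,4-bis(3-methylbut-2-enyloxy)phenyl]-5-hydroxy-7-(triisopropylsilyloxy)chroman-4-one
Conditions: prenol (2.3 equiv), PPh3 (2.4 equiv), DIAD (2.4 equiv, slow addition), THF, 0 °C → rt
Reagents that add atoms: prenol, CC(C)=CCO (two equivalents incorporated as prenyl; its oxygen leaves as Ph3P=O)
Why: Double Mitsunobu etherification (SN2 at the primary allylic carbon, no added base) alkylates the two catechol OH groups and spares the least acidic chelated 5-OH and the silyl ether; capping 4'-OH closes the quinone-methide ring-opening path, so C2 stays S.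

**Step 3**
Reactants: **5**
Product: **6**, (2S)-2-[3,4-bis(3-methylbut-2-enyloxy)phenyl]-5,7-dihydroxychroman-4-one
Conditions: Et3N·3HF (3 equiv), THF, 0 °C → rt (can be added directly to the crude step 2 mixture)
Reagents that add atoms: none
Why: Fluoride desilylation of an aryl silyl ether with a good phenoxide leaving group in a slightly acidic medium, to which the prenyl ethers, the ketone and C2 are inert.

**Step 4 (key step)**
Reactants: **6**
Product: **7**, sigmoidin A, (2S)-2-[3,4-dihydroxy-2,5-bis(3-methylbut-2-enyl)phenyl]-5,7-dihydroxychroman-4-one
Conditions: hν (254 nm, low-pressure Hg, FEP flow coil, irradiated until both ether groups are consumed), 0.5 mM in Ar-sparged 0.1 M aq SDS / 10 mM phosphate (pH 5.5), 10–15 °C; KCl, EtOAc extraction; RP-HPLC (unreacted 6 and half-rearranged material returned to the coil)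
Reagents that add atoms: none (isomerisation, C25H28O6 → C25H28O6)
Why: Proposed new method: a double photo-Claisen (two successive one-photon 1,3 O→C prenyl shifts in a single irradiation) on a catechol bis(prenyl ether) carried by an intact chiral 5-hydroxyflavanone, in which 254 nm excitation of the dialkoxyarene (at the absorption minimum of the A-ring chromophore) populates the dissociative πσ* state of an ArO–CH2 bond (BDE ≈ 50 kcal/mol) to give a singlet aryloxyl/prenyl radical pair that recombines inside the viscous micellar cage (≈ 0.3 substrate molecules per micelle) through the unhindered CH2 end of the prenyl radical and then tautomerises to the phenol; the O4' pair can end productively only at C5', because its other ortho site C3' and its para site C1' are substituted and those dienone adducts cannot tautomerise and should revert, while the O3' pair can close at C2' (1,3) or C6' (1,5), and C2' should be favoured because it is next to where the radical is born and cage confinement suppresses migration across the ring, the more so once C5' is prenylated and C6' is flanked by two carbon substituents; the two shifts may occur in either order, and both productive half-rearranged prenyl ethers still carry a photolabile ArO–CH2 bond, so continued irradiation funnels them to the same product 7; the chelated 5-OH/C4=O chromophore sheds its own excitation by picosecond excited-state proton transfer, which protects C2–O1 and C2–H so the S centre is carried through unchanged, and should also limit slower secondary photochemistry such as o-prenylphenol → chroman; the closest known reaction type is the photo-Claisen rearrangement of simple aryl allyl/prenyl mono-ethers with ortho enhancement in organised media, which has not been shown as a double shift, on a catechol, or on a flavanone.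

## Compound list
| No. | Name | SMILES | Role |
|---|---|---|---|
| 1 | (2S)-eriodictyol | Oc1ccc([C@@H]2CC(=O)c3c(O)cc(O)cc3O2)cc1O | starting material (chiral pool) |
| 2 | triisopropylsilyl chloride | CC(C)[Si](Cl)(C(C)C)C(C)C | starting material |
| 3 | (2S)-7-O-TIPS-eriodictyol | Oc1ccc([C@@H]2CC(=O)c3c(O)cc(O[Si](C(C)C)(C(C)C)C(C)C)cc3O2)cc1O | intermediate |
| 4 | prenol | CC(C)=CCO | starting material |
| 5 | (2S)-3',4'-di-O-prenyl-7-O-TIPS-eriodictyol | CC(C)=CCOc1ccc([C@@H]2CC(=O)c3c(O)cc(O[Si](C(C)C)(C(C)C)C(C)C)cc3O2)cc1OCC=C(C)C | intermediate |
| 6 | (2S)-3',4'-di-O-prenyleriodictyol | CC(C)=CCOc1ccc([C@@H]2CC(=O)c3c(O)cc(O)cc3O2)cc1OCC=C(C)C | intermediate |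
| 7 | sigmoidin A | CC(C)=CCc1cc([C@@H]2CC(=O)c3c(O)cc(O)cc3O2)c(CC=C(C)C)c(O)c1O | target |

## Summary
- **Total steps:** 4. Steps 2 and 3 can be telescoped, giving 3 isolations.
- **Longest linear sequence:** 4.
- **Stereochemical control:** the only stereocentre (C2, S) is bought in 1 and never broken. The ee is checked by chiral HPLC at 1, 3, 6 and 7.

## Steps most likely to fail

**1. Step 4 (the new step).**
- Singlet energy transfer from the B ring to the A-ring chromophore lowers the quantum yield, so long irradiation and recycling are needed.
- The C6' (1,5-shift) isomer is the expected main by-product, especially from molecules in which the O3' ether cleaves first.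
- Cage escape gives mono-prenyl catechols.
- Over-irradiation risks chroman formation from the o-prenylphenol units.
- A realistic yield is 15–25%.
- *Fallback (known chemistry):* abandon the radical-pair shift for concerted aromatic Claisen rearrangements.
  - Treat 3 with tert-butyl 2-methylbut-3-en-2-yl carbonate and Pd(PPh3)4 to give the bis(1,1-dimethylallyl) ether. If the bis-ether is too hindered, install and rearrange one ether at a time.
  - Heat it (toluene, 110 °C, or Eu(fod)3, 60–80 °C) for a double [3,3] shift, which can deliver only linear prenyl groups at C5' and C2'.
  - Remove the silyl group with Et3N·3HF to give 7.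

**2. Step 1.**
- Selectivity for 7-OH over the catechol may be insufficient.
- *Fallback:* mask the catechol transiently as its cyclic phenylboronate (PhB(OH)2, molecular sieves). Silylate the only remaining unchelated phenol (7-OH), then release the catechol on aqueous/pinacol work-up.

**3. Step 2.**
- The catechol may be sequestered as a dioxaphosphorane or stall at the mono-ether, and a transient 4'-phenoxide could erode ee.
- *Fallback:* switch to a π-prenyl-palladium electrophile, using neutral decarboxylative allylic etherification with prenyl methyl carbonate and Pd2(dba)3/dppf in THF. Any branched (1,1-dimethylallyl) ether formed gives the same aryloxyl/prenyl radical pair in step 4, or undergoes the thermal [3,3] shift, and so converges on 7.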